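**Retrosynthetic overview**

1. The target is unmasked last by hydrogenolysis of four benzyl ethers and one benzyl ester. Before that, the ring B acyl–O–C4(ring C) ester is cut, then the ring A acyl–O–C4(ring B) ester.
2. The plan rests on ring C: its C1 carboxyl sits between C2–O and C6–CH3, and its C4 oxygen must be told apart from the C2 oxygen. That array is a 2-pyrone (C5 ester, C4 oxygen, C6 methyl, C3–H) plus a two-carbon ketene acetal that supplies arene C4 with its oxygen and C5.
3. Ring C is the only ring built. The pyrone and 1,1-bis(trimethylsilyloxy)ethene combine by (4+2) addition, then lose CO2 and Me3SiOH, giving C2–OBn and C4–OSiMe3 already differentiated. The pyrone comes from dibenzyl 3-oxopentanedioate by C-acetylation, lactonization and O-benzylation.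
4. Ring A acid comes from 4-methoxy-2-methylphenol (ortho-formylation, Dakin, benzylation, Vilsmeier, Pinnick). Ring B is bought as 2,4-dihydroxy-6-methylbenzaldehyde, whose formyl group serves as a masked carboxyl.
5. Order: ring C first, then the A–B ester, then the AB–C ester, then global deprotection.

Key step: step 5

Remark: the target has no stereocentre, so no stereocontrol is needed; dibenzyl 3-oxopentanedioate, trimethylsilyl acetate, 4-methoxy-2-methylphenol and 2,4-dihydroxy-6-methylbenzaldehyde are taken as purchasable. Pyrone locants follow the 2-pyrone convention (O1, C2=O, C6–CH3).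

**Route**

Step 1
Reactants: 1 dibenzyl 3-oxopentanedioate; 2 acetyl chloride
Product: 3 dibenzyl 2-acetyl-3-oxopentanedioate
Conditions: MgCl2, pyridine, CH2Cl2, 0 °C → rt; then 1 M HCl
Reagents that add atoms: none
Why: Soft enolization of the β-keto diester by MgCl2/pyridine and C-acylation of the chelated magnesium enolate (Rathke-type acylation) should give the monoacetyl compound, because the product is held as a stable magnesium chelate that resists a second acylation.

Step 2
Reactants: 3 dibenzyl 2-acetyl-3-oxopentanedioate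
Product: 4 benzyl 4-hydroxy-6-methyl-2-oxo-2H-pyran-5-carboxylate
Conditions: DBU, PhMe, 80 °C; then 1 M HCl
Reagents that add atoms: none
Why: Base-mediated lactonization of a 3,5-dioxo ester (6-exo-trig addition–elimination of the acetyl enolate oxygen onto the remote benzyl ester) expels benzyl alcohol and is driven by formation of the aromatic, acidic 4-hydroxy-2-pyrone; no other ring size is accessible.

Step 3
Reactants: 4 benzyl 4-hydroxy-6-methyl-2-oxo-2H-pyran-5-carboxylate
Product: 5 benzyl 4-(benzyloxy)-6-methyl-2-oxo-2H-pyran-5-carboxylate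
Conditions: BnBr, K2CO3, DMF, 50 °C
Reagents that add atoms: benzyl bromide, BrCc1ccccc1
Why: Williamson O-alkylation of the vinylogous acid; 4-hydroxy-2-pyrones react with benzylic halides under carbonate conditions mainly at O4, giving the 4-alkoxy-2-pyrone.

Step 4
Reactants: 6 trimethylsilyl acetate
Product: 8 1,1-bis(trimethylsilyloxy)ethene, via lithium 1-(trimethylsilyloxy)ethenolate 7 (not isolated)
Conditions: LiN(iPr)2, THF, −78 °C; Me3SiCl, −78 °C → rt; distil under N2
Reagents that add atoms: chlorotrimethylsilane, C[Si](C)(C)Cl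
Why: Kinetic deprotonation of the silyl ester and O-silylation of the lithium ester enolate by the hard silicon electrophile is the standard preparation of bis(silyl) ketene acetals.

Step 5
Reactants: 5 benzyl 4-(benzyloxy)-6-methyl-2-oxo-2H-pyran-5-carboxylate; 8 1,1-bis(trimethylsilyloxy)ethene
Product: 11 benzyl 2-(benzyloxy)-6-methyl-4-(trimethylsilyloxy)benzoate, via bridged lactone cycloadduct 9 (not isolated), via bis(silyloxy)cyclohexadiene 10 (not isolated)
Conditions: 8 (4 equiv), PhMe, 120 °C, sealed tube, N2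
Reagents that add atoms: none
Why: This is an inverse-electron-demand Diels–Alder reaction followed by retro-(4+2) loss of CO2 and 1,2-elimination, the known path from 2-pyrone-5-carboxylates and ketene acetals to 4-oxygenated benzoates. The nucleophilic CH2 terminus of 8 bonds to pyrone C6 (β-carbon of the C5 ester and vinylogous position of the lactone carbonyl) and the acetal carbon bonds to pyrone C3, either in an asynchronous concerted addition or through a zwitterion that collapses to the same bridged lactone 9. Ring C is closed by this intermolecular (4+2) addition, four carbons coming from the pyrone (C3–C6) and two from 8, and it is unmasked when 9 extrudes CO2 to diene 10, which aromatizes by losing Me3SiOH. No stereocentre is created in the product, since the two bridgehead centres of racemic 9 become sp2 carbons. The step needs regioselectivity, which the C5 ester secures by making C6 the electrophilic diene terminus, so the silyloxy group ends up para to the carboxyl-bearing carbon; which silyloxy group leaves does not matter because the acetal is symmetric. The 4-benzyloxy donor lowers the electrophilicity of the diene, hence the excess of 8 and the sealed-tube temperature.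

Step 6
Reactants: 11 benzyl 2-(benzyloxy)-6-methyl-4-(trimethylsilyloxy)benzoate
Product: 12 benzyl 2-(benzyloxy)-4-hydroxy-6-methylbenzoate
Conditions: 1 M HCl, THF, 0 °C → rt
Reagents that add atoms: none
Why: Acid-catalysed hydrolysis of the labile aryl trimethylsilyl ether should free only the C4 phenol, the benzyl ether and the hindered benzyl ester being inert to dilute acid.

Step 7
Reactants: 13 4-methoxy-2-methylphenol
Product: 15 2-hydroxy-5-methoxy-3-methylbenzaldehyde, via 2-(hydroxymethyl)-4-methoxy-6-methylphenol 14 (not isolated)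
Conditions: MgCl2, Et3N, (CH2O)n, MeCN, reflux; then 1 M HCl
Reagents that add atoms: paraformaldehyde (as formaldehyde), C=O
Why: Magnesium phenoxide-directed ortho-formylation (Casnati–Skattebøl) delivers formaldehyde to the only free ortho position, and a second formaldehyde oxidizes the benzylic alkoxide by hydride transfer; the para position is blocked by the methoxy group.

Step 8
Reactants: 15 2-hydroxy-5-methoxy-3-methylbenzaldehyde
Product: 17 5-methoxy-3-methylbenzene-1,2-diol, via 2-hydroxy-5-methoxy-3-methylphenyl formate 16 (not isolated)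
Conditions: 30% H2O2, NaOH, H2O/THF, 0 °C → rt, N2; then HCl
Reagents that add atoms: hydrogen peroxide, OO
Why: Dakin oxidation: hydroperoxide adds to the aldehyde, the electron-rich ortho-hydroxyaryl group migrates to oxygen, and the aryl formate is saponified in the same flask; the air-sensitive catechol is carried on at once.

Step 9
Reactants: 17 5-methoxy-3-methylbenzene-1,2-diol
Product: 18 1,2-bis(benzyloxy)-5-methoxy-3-methylbenzene
Conditions: BnBr (2.2 equiv), K2CO3, DMF, 60 °C, N2
Reagents that add atoms: benzyl bromide, BrCc1ccccc1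
Why: Double Williamson etherification of the catechol under carbonate conditions.

Step 10
Reactants: 18 1,2-bis(benzyloxy)-5-methoxy-3-methylbenzene
Product: 20 4,5-bis(benzyloxy)-2-methoxy-6-methylbenzaldehyde, via aryl iminium chloride 19 (not isolated)
Conditions: POCl3, DMF, 0 → 70 °C; then H2O, 50 °C
Reagents that add atoms: N,N-dimethylformamide, CN(C)C=O; water, O
Why: Vilsmeier–Haack formylation should occur at C4 of 18 (para to the C1 benzyloxy group, ortho to methoxy and methyl) and not at the position between two alkoxy groups, as 1,2,4-trialkoxybenzenes and 3,5-dialkoxytoluenes do; benzyl ethers tolerate the conditions.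

Step 11
Reactants: 20 4,5-bis(benzyloxy)-2-methoxy-6-methylbenzaldehyde
Product: 21 4,5-bis(benzyloxy)-2-methoxy-6-methylbenzoic acid
Conditions: NaClO2, NaH2PO4, 2-methyl-2-butene, t-BuOH/H2O, rt
Reagents that add atoms: sodium chlorite, [Na+].[O-]Cl=O
Why: Pinnick oxidation converts hindered, electron-rich aryl aldehydes to acids, the alkene scavenging hypochlorous acid so that the ring is not chlorinated.

Step 12
Reactants: 21 4,5-bis(benzyloxy)-2-methoxy-6-methylbenzoic acid; 22 2,4-dihydroxy-6-methylbenzaldehyde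
Product: 24 4-formyl-3-hydroxy-5-methylphenyl 4,5-bis(benzyloxy)-2-methoxy-6-methylbenzoate, via 4,5-bis(benzyloxy)-2-methoxy-6-methylbenzoyl chloride 23 (not isolated)
Conditions: (COCl)2, cat. DMF, CH2Cl2, 0 °C → rt, evaporate; then 22 (1.2 equiv), Et3N, cat. DMAP, CH2Cl2, 0 °C → rt
Reagents that add atoms: none
Why: Acid chloride formation and DMAP-catalysed acyl transfer should esterify only the 4-hydroxyl of 22, because the 2-hydroxyl is locked in a hydrogen bond to the formyl group and is much less nucleophilic.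

Step 13
Reactants: 24 4-formyl-3-hydroxy-5-methylphenyl 4,5-bis(benzyloxy)-2-methoxy-6-methylbenzoate
Product: 25 3-(benzyloxy)-4-formyl-5-methylphenyl 4,5-bis(benzyloxy)-2-methoxy-6-methylbenzoate
Conditions: BnBr, K2CO3, DMF, rt
Reagents that add atoms: benzyl bromide, BrCc1ccccc1
Why: Williamson benzylation of the chelated phenol; the aryl ester should survive because the ring A acyl carbon is shielded by its two ortho substituents (a mesitoate-like ester).

Step 14
Reactants: 25 3-(benzyloxy)-4-formyl-5-methylphenyl 4,5-bis(benzyloxy)-2-methoxy-6-methylbenzoate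
Product: 26 2-(benzyloxy)-4-{[4,5-bis(benzyloxy)-2-methoxy-6-methylbenzoyl]oxy}-6-methylbenzoic acid
Conditions: NaClO2, NaH2PO4, 2-methyl-2-butene, t-BuOH/H2O/THF, rt
Reagents that add atoms: sodium chlorite, [Na+].[O-]Cl=O
Why: Pinnick oxidation at about pH 4 unmasks the ring B carboxyl without touching the aryl ester or the benzyl ethers.

Step 15
Reactants: 26 2-(benzyloxy)-4-{[4,5-bis(benzyloxy)-2-methoxy-6-methylbenzoyl]oxy}-6-methylbenzoic acid; 12 benzyl 2-(benzyloxy)-4-hydroxy-6-methylbenzoate
Product: 28 benzyl 2-(benzyloxy)-4-{[2-(benzyloxy)-4-{[4,5-bis(benzyloxy)-2-methoxy-6-methylbenzoyl]oxy}-6-methylbenzoyl]oxy}-6-methylbenzoate, via didepside acid chloride 27 (not isolated)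
Conditions: (COCl)2, cat. DMF, CH2Cl2, 0 °C → rt, evaporate; then 12, Et3N, DMAP, CH2Cl2, rt
Reagents that add atoms: none
Why: Acid chloride esterification of the unhindered C4 phenol of 12 under DMAP catalysis; the aroyl chloride has no α-hydrogen and the existing aryl ester is inert to oxalyl chloride.

Step 16
Reactants: 28 fully benzylated tridepside benzyl ester
Product: 29 4-{[4-{[4,5-dihydroxy-2-methoxy-6-methylbenzoyl]oxy}-2-hydroxy-6-methylbenzoyl]oxy}-2-hydroxy-6-methylbenzoic acid (CNP0222366.0)
Conditions: H2 (1 atm), 10% Pd/C, EtOAc, rt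
Reagents that add atoms: none
Why: Heterogeneous hydrogenolysis should remove the four benzyl ethers and the benzyl ester, leaving the two aryl ester links and the methyl ether intact.

**Compound list**

1 | dibenzyl 3-oxopentanedioate | O=C(CC(=O)OCc1ccccc1)CC(=O)OCc1ccccc1 | starting material
2 | acetyl chloride | CC(=O)Cl | starting material
3 | dibenzyl 2-acetyl-3-oxopentanedioate (largely enolized) | CC(=O)C(C(=O)OCc1ccccc1)C(=O)CC(=O)OCc1ccccc1 | intermediate
4 | benzyl 4-hydroxy-6-methyl-2-oxo-2H-pyran-5-carboxylate | Cc1oc(=O)cc(O)c1C(=O)OCc1ccccc1 | intermediate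
5 | benzyl 4-(benzyloxy)-6-methyl-2-oxo-2H-pyran-5-carboxylate | Cc1oc(=O)cc(OCc2ccccc2)c1C(=O)OCc1ccccc1 | intermediate
6 | trimethylsilyl acetate | CC(=O)O[Si](C)(C)C | starting material
7 | lithium 1-(trimethylsilyloxy)ethenolate | [Li+].C=C([O-])O[Si](C)(C)C | intermediate
8 | 1,1-bis(trimethylsilyloxy)ethene | C=C(O[Si](C)(C)C)O[Si](C)(C)C | intermediate
9 | benzyl 5-(benzyloxy)-1-methyl-3-oxo-8,8-bis(trimethylsilyloxy)-2-oxabicyclo[2.2.2]oct-5-ene-6-carboxylate (racemic, bridgeheads fixed by the bicycle) | CC12CC(O[Si](C)(C)C)(O[Si](C)(C)C)C(C(=O)O1)C(OCc1ccccc1)=C2C(=O)OCc1ccccc1 | intermediate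
10 | benzyl 2-(benzyloxy)-6-methyl-4,4-bis(trimethylsilyloxy)cyclohexa-2,6-diene-1-carboxylate | CC1=C(C(=O)OCc2ccccc2)C(OCc2ccccc2)=CC(O[Si](C)(C)C)(O[Si](C)(C)C)C1 | intermediate
11 | benzyl 2-(benzyloxy)-6-methyl-4-(trimethylsilyloxy)benzoate | Cc1cc(O[Si](C)(C)C)cc(OCc2ccccc2)c1C(=O)OCc1ccccc1 | intermediate
12 | benzyl 2-(benzyloxy)-4-hydroxy-6-methylbenzoate | Cc1cc(O)cc(OCc2ccccc2)c1C(=O)OCc1ccccc1 | intermediate
13 | 4-methoxy-2-methylphenol | COc1ccc(O)c(C)c1 | starting material
14 | 2-(hydroxymethyl)-4-methoxy-6-methylphenol | COc1cc(C)c(O)c(CO)c1 | intermediate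
15 | 2-hydroxy-5-methoxy-3-methylbenzaldehyde | COc1cc(C)c(O)c(C=O)c1 | intermediate
16 | 2-hydroxy-5-methoxy-3-methylphenyl formate | COc1cc(C)c(O)c(OC=O)c1 | intermediate
17 | 5-methoxy-3-methylbenzene-1,2-diol | COc1cc(C)c(O)c(O)c1 | intermediate
18 | 1,2-bis(benzyloxy)-5-methoxy-3-methylbenzene | COc1cc(C)c(OCc2ccccc2)c(OCc2ccccc2)c1 | intermediate
19 | N-[4,5-bis(benzyloxy)-2-methoxy-6-methylbenzylidene]-N-methylmethanaminium chloride | COc1cc(OCc2ccccc2)c(OCc2ccccc2)c(C)c1C=[N+](C)C.[Cl-] | intermediate
20 | 4,5-bis(benzyloxy)-2-methoxy-6-methylbenzaldehyde | COc1cc(OCc2ccccc2)c(OCc2ccccc2)c(C)c1C=O | intermediate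
21 | 4,5-bis(benzyloxy)-2-methoxy-6-methylbenzoic acid | COc1cc(OCc2ccccc2)c(OCc2ccccc2)c(C)c1C(=O)O | intermediate
22 | 2,4-dihydroxy-6-methylbenzaldehyde | Cc1cc(O)cc(O)c1C=O | starting material
23 | 4,5-bis(benzyloxy)-2-methoxy-6-methylbenzoyl chloride | COc1cc(OCc2ccccc2)c(OCc2ccccc2)c(C)c1C(=O)Cl | intermediate
24 | 4-formyl-3-hydroxy-5-methylphenyl 4,5-bis(benzyloxy)-2-methoxy-6-methylbenzoate | COc1cc(OCc2ccccc2)c(OCc2ccccc2)c(C)c1C(=O)Oc1cc(C)c(C=O)c(O)c1 | intermediate
25 | 3-(benzyloxy)-4-formyl-5-methylphenyl 4,5-bis(benzyloxy)-2-methoxy-6-methylbenzoate | COc1cc(OCc2ccccc2)c(OCc2ccccc2)c(C)c1C(=O)Oc1cc(C)c(C=O)c(OCc2ccccc2)c1 | intermediate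
26 | 2-(benzyloxy)-4-{[4,5-bis(benzyloxy)-2-methoxy-6-methylbenzoyl]oxy}-6-methylbenzoic acid | COc1cc(OCc2ccccc2)c(OCc2ccccc2)c(C)c1C(=O)Oc1cc(C)c(C(=O)O)c(OCc2ccccc2)c1 | intermediate
27 | 2-(benzyloxy)-4-{[4,5-bis(benzyloxy)-2-methoxy-6-methylbenzoyl]oxy}-6-methylbenzoyl chloride | COc1cc(OCc2ccccc2)c(OCc2ccccc2)c(C)c1C(=O)Oc1cc(C)c(C(=O)Cl)c(OCc2ccccc2)c1 | intermediate
28 | benzyl 2-(benzyloxy)-4-{[2-(benzyloxy)-4-{[4,5-bis(benzyloxy)-2-methoxy-6-methylbenzoyl]oxy}-6-methylbenzoyl]oxy}-6-methylbenzoate | COc1cc(OCc2ccccc2)c(OCc2ccccc2)c(C)c1C(=O)Oc1cc(C)c(C(=O)Oc2cc(C)c(C(=O)OCc3ccccc3)c(OCc3ccccc3)c2)c(OCc2ccccc2)c1 | intermediate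
29 | 4-{[4-{[4,5-dihydroxy-2-methoxy-6-methylbenzoyl]oxy}-2-hydroxy-6-methylbenzoyl]oxy}-2-hydroxy-6-methylbenzoic acid | COc1cc(O)c(O)c(C)c1C(=O)Oc1cc(C)c(C(=O)Oc2cc(C)c(C(=O)O)c(O)c2)c(O)c1 | target

**Step count and risks**

Total step count: 16. Longest linear sequence: 10 steps (steps 7–16, from 13 to 29).

Steps most likely to fail:

1. Step 5. The 4-benzyloxy group makes the pyrone a weaker electron-poor diene, so the cycloaddition may be slower than thermal O-to-C silyl migration or adventitious hydrolysis of the ketene acetal, leaving the pyrone unconsumed. Fallback, setting out from 22 and returning at 12: ring C is taken from the purchased arene. Allyl bromide and KHCO3 in DMF should alkylate only the non-chelated 4-hydroxyl to give 4-(allyloxy)-2-hydroxy-6-methylbenzaldehyde F1. Benzyl bromide and K2CO3 then give 4-(allyloxy)-2-(benzyloxy)-6-methylbenzaldehyde F2. Pinnick oxidation (NaClO2, NaH2PO4, 2-methyl-2-butene) gives 4-(allyloxy)-2-(benzyloxy)-6-methylbenzoic acid F3. Benzyl bromide and K2CO3 give benzyl 4-(allyloxy)-2-(benzyloxy)-6-methylbenzoate F4. Pd(PPh3)4, a complex of zerovalent palladium, with morpholine in THF removes the allyl group to give 12.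

2. Step 13. Benzylation of the hydrogen-bonded 2-hydroxyl may be slow enough that carbonate or adventitious hydroxide attacks the aryl ester, whose 4-formylphenoxide is a good leaving group, with loss of the ring A acyl group. Fallback, setting out from 24 and returning at 29: the benzyl ether and the acid chloride are both avoided. Pinnick oxidation of 24 gives 4-{[4,5-bis(benzyloxy)-2-methoxy-6-methylbenzoyl]oxy}-2-hydroxy-6-methylbenzoic acid F5. Carbodiimide coupling of this salicylic acid with 12 (DCC, PhMe/CH2Cl2, rt), in which the chelated ortho-hydroxyl does not compete, gives benzyl 2-(benzyloxy)-4-{[4-{[4,5-bis(benzyloxy)-2-methoxy-6-methylbenzoyl]oxy}-2-hydroxy-6-methylbenzoyl]oxy}-6-methylbenzoate F6. Hydrogenolysis over 10% Pd/C gives 29.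

3. Step 10. The Vilsmeier electrophile may attack the other free position of 18 (C6, between the benzyloxy and methoxy groups) to a competitive extent, giving an isomeric aldehyde that is hard to separate. Fallback, setting out from 22 and returning at 20: the carbonyl carbon is in place from the start and the C5 oxygen is introduced para to the free phenol. Benzyl bromide and KHCO3 give 4-(benzyloxy)-2-hydroxy-6-methylbenzaldehyde F7. Elbs persulfate oxidation (K2S2O8, aq. NaOH, pyridine) gives potassium 6-(benzyloxy)-3-formyl-4-hydroxy-2-methylphenyl sulfate F8, which aqueous HCl hydrolyses to 4-(benzyloxy)-2,5-dihydroxy-6-methylbenzaldehyde F9. One equivalent of benzyl bromide with K2CO3 should alkylate the non-chelated 5-hydroxyl to give 4,5-bis(benzyloxy)-2-hydroxy-6-methylbenzaldehyde F10. MeI and K2CO3 in DMF then methylate the chelated hydroxyl to give 20.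

Further compounds
F1 | step 5 | 4-(allyloxy)-2-hydroxy-6-methylbenzaldehyde | Cc1cc(OCC=C)cc(O)c1C=O
F2 | step 5 | 4-(allyloxy)-2-(benzyloxy)-6-methylbenzaldehyde | Cc1cc(OCC=C)cc(OCc2ccccc2)c1C=O
F3 | step 5 | 4-(allyloxy)-2-(benzyloxy)-6-methylbenzoic acid | Cc1cc(OCC=C)cc(OCc2ccccc2)c1C(=O)O
F4 | step 5 | benzyl 4-(allyloxy)-2-(benzyloxy)-6-methylbenzoate | Cc1cc(OCC=C)cc(OCc2ccccc2)c1C(=O)OCc1ccccc1
F5 | step 13 | 4-{[4,5-bis(benzyloxy)-2-methoxy-6-methylbenzoyl]oxy}-2-hydroxy-6-methylbenzoic acid | COc1cc(OCc2ccccc2)c(OCc2ccccc2)c(C)c1C(=O)Oc1cc(C)c(C(=O)O)c(O)c1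
F6 | step 13 | benzyl 2-(benzyloxy)-4-{[4-{[4,5-bis(benzyloxy)-2-methoxy-6-methylbenzoyl]oxy}-2-hydroxy-6-methylbenzoyl]oxy}-6-methylbenzoate | COc1cc(OCc2ccccc2)c(OCc2ccccc2)c(C)c1C(=O)Oc1cc(C)c(C(=O)Oc2cc(C)c(C(=O)OCc3ccccc3)c(OCc3ccccc3)c2)c(O)c1
F7 | step 10 | 4-(benzyloxy)-2-hydroxy-6-methylbenzaldehyde | Cc1cc(OCc2ccccc2)cc(O)c1C=O
F8 | step 10 | potassium 6-(benzyloxy)-3-formyl-4-hydroxy-2-methylphenyl sulfate | Cc1c(OS(=O)(=O)[O-])c(OCc2ccccc2)cc(O)c1C=O.[K+]
F9 | step 10 | 4-(benzyloxy)-2,5-dihydroxy-6-methylbenzaldehyde | Cc1c(O)c(OCc2ccccc2)cc(O)c1C=O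
F10 | step 10 | 4,5-bis(benzyloxy)-2-hydroxy-6-methylbenzaldehyde | Cc1c(OCc2ccccc2)c(OCc2ccccc2)cc(O)c1C=O
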